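All runs are calculated with made-up constants; the scatter is artificial.

The constants of this scheme are hidden, so whatever is reckoned here has to come out of the readings of the earlier runs.

| flask | starting material | partner | capture agent | remark | time |
|---|---|---|---|---|---|
| east | 0.18 M | 0.324 M | 0.018 M | run made earlier |  |
| south | 0.25 M | 0.324 M | 0.018 M | run made earlier |  |
| south-west | 0.40 M | 0.324 M | 0.018 M | run made earlier |  |
| south-east | 0.18 M | 0.324 M | 0.0090 M | run made earlier |  |
| delta | 0.18 M (fed, over 6.0 h) | 0.324 M | 0.0180 M | all else is in the flask from the start; the feed brings no volume worth counting | 30 h |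
| epsilon | 0.18 M (fed, over 40 min) | 0.324 M | 0.0180 M | all else is in the flask from the start; the feed brings no volume worth counting | 30 h |
| zeta | 0.18 M | 0.324 M | 0.0180 M | everything together at the start | 30 h |
| alpha | 0.18 M | 0.324 M (fed, over 6.0 h) | 0.0180 M | all else is in the flask from the start; the feed brings no volume worth counting | 30 h |
| eta | 0.18 M (in portions, 2, over 6.0 h) | 0.324 M | 0.0180 M | first portion at the start, last at 6.0 h | 30 h |

| run | time / h | target / % | trapped intermediate / % | starting material / % |
|---|---|---|---|---|
| east | 1.33 | 0.2 | 0.2 | 97.7 |
| east | 2.50 | 0.4 | 0 | 95.5 |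
| east | 5.00 | 0.7 | 0.5 | 91.2 |
| east | 10.0 | 1.6 | 0.5 | 83.1 |
| east | 20.0 | 5.6 | 1.6 | 69.5 |
| south | 4.00 | 0.1 | 0 | 93.0 |
| south | 8.00 | 0.6 | 0.1 | 86.5 |
| south | 10.0 | 1.0 | 0.5 | 83.4 |
| south | 15.0 | 3.2 | 0.7 | 75.4 |
| south | 20.0 | 5.3 | 1.4 | 69.6 |
| south-west | 1.50 | 0.3 | 0.2 | 97.4 |
| south-west | 5.00 | 0.2 | 0.1 | 91.6 |
| south-west | 8.00 | 1.3 | 0.4 | 86.3 |
| south-west | 12.0 | 1.8 | 0 | 80.0 |
| south-west | 20.0 | 4.9 | 1.3 | 68.7 |
| south-east | 4.00 | 0.1 | 0.2 | 93.1 |
| south-east | 8.00 | 1.5 | 0.3 | 86.8 |
| south-east | 10.0 | 1.7 | 0.1 | 83.2 |
| south-east | 15.0 | 3.4 | 0.2 | 75.2 |
| south-east | 20.0 | 5.4 | 0.2 | 69.4 |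

(scatter of a reading: 0.3 percentage points)

- percentages count the starting material that a species holds: one side product counts as two
- target is meant together with its idle adduct
- steps that have been proposed: starting material -> open intermediate; partner + open intermediate -> target; 2 partner -> homo product; partner + target <-> idle adduct; open intermediate + capture agent -> trapped intermediate; starting material + target -> side product

- the best flask by share of target in target plus trapped intermediate; "all alike" if 1.5 percentage points covers them all (delta / epsilon / zeta / alpha / eta / all alike)
- share of target in target plus trapped intermediate at the end, delta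
- share of target in target plus trapped intermediate at the end, epsilon
- share of target in target plus trapped intermediate at the end, zeta
- share of target in target plus trapped intermediate at the end, alpha
- share of target in target plus trapped intermediate at the end, eta

East gives starting material a half-life of 38.1 h. At 20.0 h, south and south-west read nearly the same percentages as east, though their charges differ. Halving [capture agent] in south-east left target at 5.4 % but took trapped intermediate from 1.6 % to 0.2 %.

So I read open intermediate as choosing between partner and capture agent. Pooling east, south and south-west at 20.0 h gives target over trapped intermediate of 3.67. Multiplied by [capture agent]/[partner] as charged, this ratio becomes the branch constant, a selectivity factor, of 0.204.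

Two chemists use this differently. The first asks for the end state. Capture agent is charged at 10.0 % of the starting material, so trapped intermediate must stop there, and she looks for the share to climb as it comes near. She therefore expects zeta, further along, to stand clear of fed delta.

The second asks how far along the flask is. The 30 h run is shorter than the half-life, which leaves about 57.9 % of the starting material unopened, and the east reading of trapped intermediate lies far below the cap. A 6.0 h feed is short beside 38.1 h, and a ratio does not ask when a molecule opened. Delta, epsilon, zeta, alpha and eta are charged with the same 0.324 M and 0.0180 M, so the branch constant gives him a share of 78.6 % for each.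

The forecast, on his side but a little higher, says all alike, with 79.5 % for delta, 80 % for epsilon, 80 % for zeta, 79.3 % for alpha and 79.5 % for eta, in the words “Feeding starting material only delays the same partition”.

The flasks give all alike: delta 80.2 %, epsilon 80.6 %, zeta 80.6 %, alpha 81.0 %, eta 80.2 %, a spread of 0.80 percentage points, inside the margin.

    starting material → open intermediate (k = 5.10 × 10⁻⁶ s⁻¹)
    partner + open intermediate → target (k = 2.10 × 10⁻⁵ M⁻¹ s⁻¹)
    2 partner → homo product (k = 6.50 × 10⁻⁶ M⁻¹ s⁻¹)
    partner + target ⇌ idle adduct, settled at all times (K = 3.30 M⁻¹)
    open intermediate + capture agent → trapped intermediate (k = 7.50 × 10⁻⁵ M⁻¹ s⁻¹)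
    starting material + target → side product (k = 1.10 × 10⁻⁵ M⁻¹ s⁻¹)

At 300 h delta reads 84.7 %, with capture agent at 0.894 % of its charge and trapped intermediate at 9.91 %, beside the cap of 10.0 %; that is the first chemist's region. A neighbour of delta is charged with 0.072 M of capture agent, all else held. For it, the branch constant of 0.204 gives target over trapped intermediate of 0.919, so a share of 47.9 %. At 30.0 h that neighbour holds target 7.34 % and trapped intermediate 7.28 %, a share of 50.2 %.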